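## Retrosynthetic overview

1. The target is a trans-fused bicyclo[5.3.0]decane (daucane) with a tertiary C4–O vanillate and a free C6–OH. Ring A (five-membered) is C1 (quaternary, Me)–C2–C3–C4 (acyloxy, iPr)–C5 (H); ring B (seven-membered) is C1–C5–C6 (OH)–C7–C8 (Me)–C9–C10, with the epoxide on C8–C9.
2. Late disconnections: the C8–C9 epoxide (directed by the homoallylic C6–OH), the C4–O aroyl bond (tertiary alkoxide plus O-benzylvanilloyl chloride) and the C8 methyl (from a CO2Me group).
3. The C4–OH/H5/C6–OH triad comes from a C4=C5–C6=O enone by C6–OH-directed epoxidation, SmI2 opening and 1,3-anti reduction; the enone comes from a C4-oxo/C6-ethoxy vinylogous ester by isopropyl addition and transposition.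
4. The feature on which the strategy rests: in ring B the oxygenated C6, the C7 methylene, the C8=C9 alkene (C8 carrying a one-carbon group) and C10 bonded to the quaternary C1 are the imprint of a 2-oxy-1,3-diene (C1=C5–C6(OEt)=C7) joined to a three-carbon vinylcarbenoid (C8, C9, C10).
5. Ring order: ring A is bought as 3-methylcyclopentenone; ring B closes in the key step (cyclopropanation makes C7–C8, the Cope step makes C1–C10); both oxiranes are made later on the intact bicycle.

Key step: step 6

Assumption: the dirhodium prolinate catalyst is taken to select the carbenoid face on this 1,1-disubstituted enol ether in its usual sense for terminal alkenes, which puts the S-configured catalyst on the 8aR series; if the sense proves opposite, the R-configured catalyst is used in the same way.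

## Route

Step 1
Reactants: 1 3-methylcyclopent-2-en-1-one
Product: 3 2-bromo-3-methylcyclopent-2-en-1-one, via dibromo ketone 2 (not isolated)
Conditions: Br2, CH2Cl2, 0 °C; then Et3N, 0 °C → rt
Reagents that add atoms: bromine, BrBr
Why: Bromine adds across the enone alkene and triethylamine removes HBr from the α-bromo ketone, restoring the enone with bromine at C2 (bromination–dehydrobromination); no stereocentre remains.

Step 2
Reactants: 3 2-bromo-3-methylcyclopent-2-en-1-one; 4 tributyl(1-ethoxyvinyl)stannane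
Product: 5 2-(1-ethoxyethenyl)-3-methylcyclopent-2-en-1-one
Conditions: Pd(PPh3)4 (5 mol %), CuI (10 mol %), CsF, DMF, 45 °C; chromatography on Et3N-deactivated silica
Reagents that add atoms: none
Why: Zerovalent palladium inserts into the C(sp2)–Br bond of the α-bromoenone and the α-alkoxyvinyl group is transferred from tin (Stille coupling); the acid-labile enol ether survives the non-acidic work-up.

Step 3
Reactants: 6 methyl acetoacetate
Product: 7 methyl 2-diazo-3-oxobutanoate
Conditions: 4-acetamidobenzenesulfonyl azide, Et3N, MeCN, 0 °C → rt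
Reagents that add atoms: 4-acetamidobenzenesulfonyl azide, CC(=O)Nc1ccc(cc1)S(=O)(=O)N=[N+]=[N-]
Why: The active methylene is deprotonated and takes the diazo group from the sulfonyl azide (Regitz diazo transfer).

Step 4
Reactants: 7 methyl 2-diazo-3-oxobutanoate
Product: 8 methyl 2-diazo-3-hydroxybutanoate (racemic)
Conditions: NaBH4, MeOH, 0 °C
Reagents that add atoms: none
Why: Borohydride reduces the ketone and leaves the ester-stabilised diazo group intact (chemoselective carbonyl reduction); the carbinol stereocentre is removed in the next step.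

Step 5
Reactants: 8 methyl 2-diazo-3-hydroxybutanoate (racemic)
Product: 9 methyl 2-diazobut-3-enoate
Conditions: POCl3, Et3N, CH2Cl2, 0 °C; cold pentane extraction, used at once as a cold solution
Reagents that add atoms: none
Why: Activation of the hydroxyl by POCl3 and base-induced β-elimination give the vinyldiazoacetate (dehydration), which is kept cold and used at once because it electrocyclises to a 3H-pyrazole on standing.

Step 6
Reactants: 5 2-(1-ethoxyethenyl)-3-methylcyclopent-2-en-1-one; 9 methyl 2-diazobut-3-enoate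
Product: 11 methyl (8aR)-4-ethoxy-8a-methyl-3-oxo-1,2,3,5,8,8a-hexahydroazulene-6-carboxylate, via cis-divinylcyclopropane 10 (not isolated)
Conditions: Rh2(S-DOSP)4 (2 mol %), hexane–toluene, −40 °C, slow addition of cold 9 (2 equiv); then rt → 80 °C (toluene)
Reagents that add atoms: none
Why: The rhodium vinylcarbenoid formed from 9 by loss of N2 adds to the terminal CH2 of the ethoxyvinyl group of 5, the only electron-rich and unhindered alkene (the enone alkene is tetrasubstituted and electron-poor), and forms C7–C8 and C6–C8 of cyclopropane 10 with the small ethoxy group syn to the ester and the cyclopentenyl group syn to the vinyl group. The cis-divinylcyclopropane then undergoes a [3,3] sigmatropic (Cope) rearrangement through the boat transition state, breaking the donor–acceptor-weakened C6–C8 bond and forming C1–C10, so ring B closes by sigmatropic bonding of the vinyl terminus C10 to the methyl-bearing ring carbon C1; the (Z)-methyl at that terminus slows the step, hence the warming. The closest known reaction type is the tandem cyclopropanation/Cope rearrangement (formal [4+3] cycloaddition) of vinyldiazoacetates with 1,3-dienes under chiral dirhodium carboxylate catalysis. The one new stereocentre, C1, is controlled by the catalyst, which fixes the configuration of the carbenoid carbon C8 in 10; the stereospecific boat Cope step relays it to C1. The step needs site selectivity (enol ether over enone), cis-divinyl diastereoselectivity and carbenoid rather than vinylogous reactivity, and these rest on the electronic difference between the two alkenes, on the size difference between ethoxy and the ring, and on the non-polar solvent at low temperature.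

Step 7
Reactants: 11 methyl (8aR)-4-ethoxy-8a-methyl-3-oxo-1,2,3,5,8,8a-hexahydroazulene-6-carboxylate
Product: 13 methyl (8aR)-8a-methyl-4-oxo-3-(propan-2-yl)-1,2,4,5,8,8a-hexahydroazulene-6-carboxylate, via tertiary carbinol 12 (not isolated)
Conditions: iPrMgCl, CeCl3 (anhydrous), THF, −78 °C; then 1 M HCl, THF, 0 °C, short contact
Reagents that add atoms: isopropylmagnesium chloride, CC(C)[Mg]Cl; water, O
Why: The organocerium reagent adds 1,2 to the vinylogous-ester carbonyl C4 without enolisation and faster than to the conjugated methyl ester, and cold aqueous acid then ionises the tertiary allylic carbinol and hydrolyses the enol ether to the transposed C4=C5–C6=O enone (Stork–Danheiser sequence); the C4 carbinol centre of 12 is destroyed and C1 is untouched.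

Step 8
Reactants: 13 methyl (8aR)-8a-methyl-4-oxo-3-(propan-2-yl)-1,2,4,5,8,8a-hexahydroazulene-6-carboxylate
Product: 14 methyl (4R,8aR)-4-hydroxy-8a-methyl-3-(propan-2-yl)-1,2,4,5,8,8a-hexahydroazulene-6-carboxylate (C6–OH syn to the C1 methyl)
Conditions: (S)-2-methyl-CBS-oxazaborolidine (0.3 equiv), BH3·SMe2, THF, −30 °C
Reagents that add atoms: none
Why: In the Corey–Bakshi–Shibata reduction the fully substituted alkenyl side of the C6 ketone acts as the large group, so hydride is delivered to the face anti to the C1 methyl, which is also the substrate-preferred face, and the C6 hydroxyl ends syn to that methyl; the ester and the electron-poor alkenes do not react with borane at this temperature.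

Step 9
Reactants: 14 methyl (4R,8aR)-4-hydroxy-8a-methyl-3-(propan-2-yl)-1,2,4,5,8,8a-hexahydroazulene-6-carboxylate
Product: 15 methyl (3R,3aS,4R,8aR)-3,3a-epoxy-4-hydroxy-8a-methyl-3-(propan-2-yl)-1,2,3,3a,4,5,8,8a-octahydroazulene-6-carboxylate
Conditions: VO(acac)2 (5 mol %), t-BuOOH (decane), CH2Cl2, 0 °C → rt
Reagents that add atoms: tert-butyl hydroperoxide, CC(C)(C)OO
Why: Vanadium-catalysed hydroxyl-directed epoxidation of the allylic alcohol delivers oxygen to the electron-rich tetrasubstituted C4=C5 alkene on the face of the C6 hydroxyl, that is syn to the C1 methyl, which sets the C4–O configuration; the ester-conjugated C8=C9 alkene is too electron-poor to react.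

Step 10
Reactants: 15 methyl (3R,3aS,4R,8aR)-3,3a-epoxy-4-hydroxy-8a-methyl-3-(propan-2-yl)-1,2,3,3a,4,5,8,8a-octahydroazulene-6-carboxylate
Product: 16 methyl (3R,3aR,8aR)-3,3a-epoxy-8a-methyl-4-oxo-3-(propan-2-yl)-1,2,3,3a,4,5,8,8a-octahydroazulene-6-carboxylate
Conditions: Dess–Martin periodinane, NaHCO3, CH2Cl2, 0 °C → rt
Reagents that add atoms: none
Why: The buffered hypervalent-iodine oxidation converts the secondary alcohol into the ketone under neutral conditions that neither open the epoxide nor move the C8=C9 alkene (Dess–Martin oxidation).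

Step 11
Reactants: 16 methyl (3R,3aR,8aR)-3,3a-epoxy-8a-methyl-4-oxo-3-(propan-2-yl)-1,2,3,3a,4,5,8,8a-octahydroazulene-6-carboxylate
Product: 17 methyl (3R,3aR,8aR)-3-hydroxy-8a-methyl-4-oxo-3-(propan-2-yl)-1,2,3,3a,4,5,8,8a-octahydroazulene-6-carboxylate (C4–OH syn and H5 anti to the C1 methyl)
Conditions: SmI2 (2.2 equiv), THF–MeOH, −78 °C
Reagents that add atoms: none
Why: Two single-electron transfers cleave the C5–O bond of the α,β-epoxy ketone and leave the C4–O bond with its epoxide-set configuration (reductive opening of an epoxy ketone); protonation at C5 by methanol is expected anti to the C1 methyl and the C4 oxygen, giving the trans-fused ketone, which is also the more stable C5 epimer because C6 then lies trans to the isopropyl group.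

Step 12
Reactants: 17 methyl (3R,3aR,8aR)-3-hydroxy-8a-methyl-4-oxo-3-(propan-2-yl)-1,2,3,3a,4,5,8,8a-octahydroazulene-6-carboxylate
Product: 18 methyl (3R,3aS,4S,8aR)-3,4-dihydroxy-8a-methyl-3-(propan-2-yl)-1,2,3,3a,4,5,8,8a-octahydroazulene-6-carboxylate
Conditions: Me4NBH(OAc)3, MeCN–AcOH, −30 °C
Reagents that add atoms: none
Why: The C4 hydroxyl exchanges onto boron and delivers hydride intramolecularly to the face of the C6 carbonyl on which it sits, so the new C6 hydroxyl ends anti to the C4 oxygen and anti to the C1 methyl (Evans–Saksena 1,3-anti reduction); the conjugated ester is inert to this reagent.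

Step 13
Reactants: 18 methyl (3R,3aS,4S,8aR)-3,4-dihydroxy-8a-methyl-3-(propan-2-yl)-1,2,3,3a,4,5,8,8a-octahydroazulene-6-carboxylate
Product: 19 methyl (3R,3aS,4S,8aR)-4-[(tert-butyldimethylsilyl)oxy]-3-hydroxy-8a-methyl-3-(propan-2-yl)-1,2,3,3a,4,5,8,8a-octahydroazulene-6-carboxylate
Conditions: TBSOTf (1.1 equiv), 2,6-lutidine, CH2Cl2, −78 → 0 °C
Reagents that add atoms: tert-butyldimethylsilyl trifluoromethanesulfonate, CC(C)(C)[Si](C)(C)OS(=O)(=O)C(F)(F)F
Why: The silyl triflate reacts with the secondary C6 hydroxyl, while the tertiary C4 hydroxyl, flanked by the isopropyl group and the ring fusion, does not react at low temperature (chemoselective silyl ether formation).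

Step 14
Reactants: 19 methyl (3R,3aS,4S,8aR)-4-[(tert-butyldimethylsilyl)oxy]-3-hydroxy-8a-methyl-3-(propan-2-yl)-1,2,3,3a,4,5,8,8a-octahydroazulene-6-carboxylate
Product: 20 (3R,3aS,4S,8aR)-4-[(tert-butyldimethylsilyl)oxy]-6-(hydroxymethyl)-8a-methyl-3-(propan-2-yl)-1,2,3,3a,4,5,8,8a-octahydroazulen-3-ol
Conditions: iBu2AlH (4 equiv), CH2Cl2, −78 → 0 °C; Rochelle salt work-up
Reagents that add atoms: none
Why: The aluminium hydride reduces the conjugated methyl ester 1,2 to the primary allylic alcohol and leaves the silyl ether and the alkene alone (ester reduction); the tertiary alcohol only consumes one hydride.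

Step 15
Reactants: 20 (3R,3aS,4S,8aR)-4-[(tert-butyldimethylsilyl)oxy]-6-(hydroxymethyl)-8a-methyl-3-(propan-2-yl)-1,2,3,3a,4,5,8,8a-octahydroazulen-3-ol
Product: 22 (3R,3aS,4S,8aR)-4-[(tert-butyldimethylsilyl)oxy]-6,8a-dimethyl-3-(propan-2-yl)-1,2,3,3a,4,5,8,8a-octahydroazulen-3-ol, via allylic sulfate 21 (not isolated)
Conditions: SO3·pyridine, THF, 0 °C; then LiAlH4, THF, 0 °C → rt
Reagents that add atoms: none
Why: The primary allylic alcohol is sulfated selectively over the hindered tertiary one, and hydride then displaces the sulfate at the primary carbon, giving the C8 methyl group with the C8=C9 alkene in place (reductive deoxygenation of an allylic alcohol through its sulfate monoester).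

Step 16
Reactants: 23 4-(benzyloxy)-3-methoxybenzoic acid
Product: 24 4-(benzyloxy)-3-methoxybenzoyl chloride
Conditions: (COCl)2, DMF (cat.), CH2Cl2, 0 °C → rt
Reagents that add atoms: oxalyl chloride, ClC(=O)C(Cl)=O
Why: Catalytic DMF forms the chloroiminium species that converts the acid into its chloride (acid chloride formation); the benzyl ether keeps the phenol masked.

Step 17
Reactants: 22 (3R,3aS,4S,8aR)-4-[(tert-butyldimethylsilyl)oxy]-6,8a-dimethyl-3-(propan-2-yl)-1,2,3,3a,4,5,8,8a-octahydroazulen-3-ol; 24 4-(benzyloxy)-3-methoxybenzoyl chloride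
Product: 26 (3R,3aS,4S,8aR)-4-[(tert-butyldimethylsilyl)oxy]-6,8a-dimethyl-3-(propan-2-yl)-1,2,3,3a,4,5,8,8a-octahydroazulen-3-yl 4-(benzyloxy)-3-methoxybenzoate, via lithium alkoxide 25 (not isolated)
Conditions: n-BuLi, THF, −78 °C; then 24, −78 °C → rt
Reagents that add atoms: none
Why: Deprotonation gives the lithium alkoxide of the tertiary alcohol, which attacks the aroyl chloride with no acid present that could ionise the tertiary centre (acylation of a tertiary alkoxide); the lithium counter-ion in cold THF disfavours a silyl shift from O6 to O4, and C4 keeps its configuration because its C–O bond is not broken.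

Step 18
Reactants: 26 (3R,3aS,4S,8aR)-4-[(tert-butyldimethylsilyl)oxy]-6,8a-dimethyl-3-(propan-2-yl)-1,2,3,3a,4,5,8,8a-octahydroazulen-3-yl 4-(benzyloxy)-3-methoxybenzoate
Product: 27 (3R,3aS,4S,8aR)-4-hydroxy-6,8a-dimethyl-3-(propan-2-yl)-1,2,3,3a,4,5,8,8a-octahydroazulen-3-yl 4-(benzyloxy)-3-methoxybenzoate
Conditions: HF·pyridine, THF–pyridine, 0 °C → rt
Reagents that add atoms: none
Why: Fluoride cleaves the Si–O bond under mildly acidic conditions, so no free C6 alkoxide forms that could take the acyl group from the tertiary C4 oxygen (desilylation); the benzyl ether, the ester and the alkene are inert.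

Step 19
Reactants: 27 (3R,3aS,4S,8aR)-4-hydroxy-6,8a-dimethyl-3-(propan-2-yl)-1,2,3,3a,4,5,8,8a-octahydroazulen-3-yl 4-(benzyloxy)-3-methoxybenzoate
Product: 28 (3R,3aS,4S,6R,7S,8aR)-6,7-epoxy-4-hydroxy-6,8a-dimethyl-3-(propan-2-yl)decahydroazulen-3-yl 4-(benzyloxy)-3-methoxybenzoate
Conditions: VO(acac)2 (10 mol %), t-BuOOH (decane), toluene, rt → 40 °C
Reagents that add atoms: tert-butyl hydroperoxide, CC(C)(C)OO
Why: The vanadium peroxo species bound to the homoallylic C6 hydroxyl delivers oxygen to the C8=C9 face on which that hydroxyl sits, which is also the face anti to the angular C1 methyl, so direction and sterics together set C8 and C9 (hydroxyl-directed epoxidation of a homoallylic alcohol).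

Step 20
Reactants: 28 (3R,3aS,4S,6R,7S,8aR)-6,7-epoxy-4-hydroxy-6,8a-dimethyl-3-(propan-2-yl)decahydroazulen-3-yl 4-(benzyloxy)-3-methoxybenzoate
Product: 29 (3R,3aS,4S,6R,7S,8aR)-6,7-epoxy-4-hydroxy-6,8a-dimethyl-3-(propan-2-yl)decahydroazulen-3-yl 4-hydroxy-3-methoxybenzoate (CNP0315707.1)
Conditions: H2 (1 atm), 10% Pd/C, EtOAc, rt
Reagents that add atoms: none
Why: Hydrogenolysis of the aryl benzyl ether over palladium is fast and neutral and should not touch the trialkyl epoxide, the tertiary ester or any stereocentre (O-debenzylation).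

## Compound list

1 | 3-methylcyclopent-2-en-1-one | CC1=CC(=O)CC1 | starting material
2 | 2,3-dibromo-3-methylcyclopentan-1-one (dibromo ketone, diastereomers) | CC1(Br)CCC(=O)C1Br | intermediate
3 | 2-bromo-3-methylcyclopent-2-en-1-one | CC1=C(Br)C(=O)CC1 | intermediate
4 | tributyl(1-ethoxyvinyl)stannane | CCCC[Sn](CCCC)(CCCC)C(=C)OCC | starting material
5 | 2-(1-ethoxyethenyl)-3-methylcyclopent-2-en-1-one | CCOC(=C)C1=C(C)CCC1=O | intermediate
6 | methyl acetoacetate | COC(=O)CC(C)=O | starting material
7 | methyl 2-diazo-3-oxobutanoate | COC(=O)C(=[N+]=[N-])C(C)=O | intermediate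
8 | methyl 2-diazo-3-hydroxybutanoate (racemic) | COC(=O)C(=[N+]=[N-])C(C)O | intermediate
9 | methyl 2-diazobut-3-enoate | COC(=O)C(=[N+]=[N-])C=C | intermediate
10 | methyl (1S,2R)-1-ethenyl-2-ethoxy-2-(2-methyl-5-oxocyclopent-1-en-1-yl)cyclopropane-1-carboxylate (cis-divinylcyclopropane) | C=C[C@@]1(C(=O)OC)C[C@@]1(OCC)C2=C(C)CCC2=O | intermediate
11 | methyl (8aR)-4-ethoxy-8a-methyl-3-oxo-1,2,3,5,8,8a-hexahydroazulene-6-carboxylate | O=C2CC[C@]3(C)CC=C(C(=O)OC)CC(OCC)=C32 | intermediate
12 | methyl (8aR)-4-ethoxy-3-hydroxy-8a-methyl-3-(propan-2-yl)-1,2,3,5,8,8a-hexahydroazulene-6-carboxylate (tertiary carbinol, C3 configuration not defined) | CC(C)C2(O)CC[C@]3(C)CC=C(C(=O)OC)CC(OCC)=C32 | intermediate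
13 | methyl (8aR)-8a-methyl-4-oxo-3-(propan-2-yl)-1,2,4,5,8,8a-hexahydroazulene-6-carboxylate | CC(C)C2=C3C(=O)CC(C(=O)OC)=CC[C@@]3(C)CC2 | intermediate
14 | methyl (4R,8aR)-4-hydroxy-8a-methyl-3-(propan-2-yl)-1,2,4,5,8,8a-hexahydroazulene-6-carboxylate | CC(C)C2=C3[C@H](O)CC(C(=O)OC)=CC[C@@]3(C)CC2 | intermediate
15 | methyl (3R,3aS,4R,8aR)-3,3a-epoxy-4-hydroxy-8a-methyl-3-(propan-2-yl)-1,2,3,3a,4,5,8,8a-octahydroazulene-6-carboxylate | CC(C)[C@]12CC[C@]3(C)CC=C(C(=O)OC)C[C@@H](O)[C@@]31O2 | intermediate
16 | methyl (3R,3aR,8aR)-3,3a-epoxy-8a-methyl-4-oxo-3-(propan-2-yl)-1,2,3,3a,4,5,8,8a-octahydroazulene-6-carboxylate | CC(C)[C@]12CC[C@]3(C)CC=C(C(=O)OC)CC(=O)[C@@]31O2 | intermediate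
17 | methyl (3R,3aR,8aR)-3-hydroxy-8a-methyl-4-oxo-3-(propan-2-yl)-1,2,3,3a,4,5,8,8a-octahydroazulene-6-carboxylate | CC(C)[C@]2(O)CC[C@]3(C)CC=C(C(=O)OC)CC(=O)[C@H]32 | intermediate
18 | methyl (3R,3aS,4S,8aR)-3,4-dihydroxy-8a-methyl-3-(propan-2-yl)-1,2,3,3a,4,5,8,8a-octahydroazulene-6-carboxylate | CC(C)[C@]2(O)CC[C@]3(C)CC=C(C(=O)OC)C[C@H](O)[C@H]32 | intermediate
19 | methyl (3R,3aS,4S,8aR)-4-[(tert-butyldimethylsilyl)oxy]-3-hydroxy-8a-methyl-3-(propan-2-yl)-1,2,3,3a,4,5,8,8a-octahydroazulene-6-carboxylate | CC(C)[C@]2(O)CC[C@]3(C)CC=C(C(=O)OC)C[C@H](O[Si](C)(C)C(C)(C)C)[C@H]32 | intermediate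
20 | (3R,3aS,4S,8aR)-4-[(tert-butyldimethylsilyl)oxy]-6-(hydroxymethyl)-8a-methyl-3-(propan-2-yl)-1,2,3,3a,4,5,8,8a-octahydroazulen-3-ol | CC(C)[C@]2(O)CC[C@]3(C)CC=C(CO)C[C@H](O[Si](C)(C)C(C)(C)C)[C@H]32 | intermediate
21 | pyridinium salt of the C8-CH2 sulfate monoester of 20 (allylic sulfate) | CC(C)[C@]2(O)CC[C@]3(C)CC=C(COS(=O)(=O)[O-])C[C@H](O[Si](C)(C)C(C)(C)C)[C@H]32.c1cc[nH+]cc1 | intermediate
22 | (3R,3aS,4S,8aR)-4-[(tert-butyldimethylsilyl)oxy]-6,8a-dimethyl-3-(propan-2-yl)-1,2,3,3a,4,5,8,8a-octahydroazulen-3-ol | CC(C)[C@]2(O)CC[C@]3(C)CC=C(C)C[C@H](O[Si](C)(C)C(C)(C)C)[C@H]32 | intermediate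
23 | 4-(benzyloxy)-3-methoxybenzoic acid | COc1cc(C(=O)O)ccc1OCc1ccccc1 | starting material
24 | 4-(benzyloxy)-3-methoxybenzoyl chloride | COc1cc(C(Cl)=O)ccc1OCc1ccccc1 | intermediate
25 | lithium alkoxide of 22 | CC(C)[C@]2([O-])CC[C@]3(C)CC=C(C)C[C@H](O[Si](C)(C)C(C)(C)C)[C@H]32.[Li+] | intermediate
26 | (3R,3aS,4S,8aR)-4-[(tert-butyldimethylsilyl)oxy]-6,8a-dimethyl-3-(propan-2-yl)-1,2,3,3a,4,5,8,8a-octahydroazulen-3-yl 4-(benzyloxy)-3-methoxybenzoate | COc1cc(C(=O)O[C@@]2(C(C)C)CC[C@]3(C)CC=C(C)C[C@H](O[Si](C)(C)C(C)(C)C)[C@H]32)ccc1OCc1ccccc1 | intermediate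
27 | (3R,3aS,4S,8aR)-4-hydroxy-6,8a-dimethyl-3-(propan-2-yl)-1,2,3,3a,4,5,8,8a-octahydroazulen-3-yl 4-(benzyloxy)-3-methoxybenzoate | COc1cc(C(=O)O[C@@]2(C(C)C)CC[C@]3(C)CC=C(C)C[C@H](O)[C@H]32)ccc1OCc1ccccc1 | intermediate
28 | (3R,3aS,4S,6R,7S,8aR)-6,7-epoxy-4-hydroxy-6,8a-dimethyl-3-(propan-2-yl)decahydroazulen-3-yl 4-(benzyloxy)-3-methoxybenzoate | COc1cc(C(=O)O[C@@]2(C(C)C)CC[C@]3(C)C[C@@H]4O[C@]4(C)C[C@H](O)[C@H]32)ccc1OCc1ccccc1 | intermediate
29 | (3R,3aS,4S,6R,7S,8aR)-6,7-epoxy-4-hydroxy-6,8a-dimethyl-3-(propan-2-yl)decahydroazulen-3-yl 4-hydroxy-3-methoxybenzoate (CNP0315707.1) | COc1cc(C(=O)O[C@@]2(C(C)C)CC[C@]3(C)C[C@@H]4O[C@]4(C)C[C@H](O)[C@H]32)ccc1O | target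

## Step count and risks

Total step count: 20. Longest linear sequence: 17 steps (from methyl acetoacetate 6 through steps 3–15 and 17–20).

The three steps most likely to fail:

**Step 6 (key annulation).** The cyclopropanation may place the ethoxy group, not the cyclopentenyl group, syn to the vinyl group, or the Cope step may stall at the (Z)-methyl terminus. Forcing conditions would then pass through zwitterionic opening of the donor–acceptor cyclopropane, which erases the catalyst-set configuration; the facial sense of the catalyst could also be opposite to the one assumed. Fallback, from 5 and 9, returning at 14: the annulation is run with achiral dirhodium tetrapivalate, Rh2(OPiv)4, and the mixture is heated in toluene, so that both diastereomers of the racemic cyclopropane F1 funnel by reversible ring opening into the racemic cycloheptadiene ester F2. The conditions of step 7 take F2 through the racemic tertiary carbinol F3 (not isolated) to the racemic enone F4. Luche reduction (NaBH4, CeCl3·7H2O, MeOH, −40 °C), with hydride anti to the C1 methyl, gives the racemic cis allylic alcohol F5. Lipase-catalysed acetylation (Candida antarctica lipase B, vinyl acetate, MTBE) resolves F5; the (4R) enantiomer is expected to react faster and to be isolated as the allylic acetate F6. K2CO3 in MeOH then gives 14. If the enzyme prefers the other enantiomer, 14 is the recovered alcohol.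

**Step 17 (tertiary acylation).** The crowded tertiary alkoxide may not be acylated, or the silyl group may shift from O6 to O4 under the basic conditions so that the acyl group ends on C6. Fallback, from 22, returning at 26: the acyl donor and the mode of activation are changed. Acid 23 and chloride 24 (Et3N, CH2Cl2) give the symmetrical 4-(benzyloxy)-3-methoxybenzoic anhydride F7. This acylates the neutral alcohol 22 under dual activation with MgBr2·OEt2 and Et3N in CH2Cl2 at rt; no free alkoxide is formed, so a silyl shift has no pathway.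

**Step 7 (isopropyl addition and transposition).** The organometallic may attack the conjugated methyl ester in competition with the deactivated vinylogous-ester carbonyl; prolonged acid contact could also move the C8=C9 alkene into conjugation with the new ketone. Fallback, from 11, returning at 13: the ester is masked as its carboxylate. Me3SnOH in 1,2-dichloroethane at 70 °C gives the vinylogous-ester acid F8. An excess of iPrMgCl/CeCl3 (THF, −78 → −20 °C) deprotonates the acid and adds only to C4, giving the carbinol acid F9 (not isolated). Cold 1 M HCl gives the enone acid F10, and TMSCHN2 in MeOH–toluene re-forms the methyl ester 13.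

## Further compounds

F1 | step 6 | racemic methyl 1-ethenyl-2-ethoxy-2-(2-methyl-5-oxocyclopent-1-en-1-yl)cyclopropane-1-carboxylate (both diastereomers) | C=CC1(C(=O)OC)CC1(OCC)C2=C(C)CCC2=O
F2 | step 6 | racemic methyl 4-ethoxy-8a-methyl-3-oxo-1,2,3,5,8,8a-hexahydroazulene-6-carboxylate | O=C2CCC3(C)CC=C(C(=O)OC)CC(OCC)=C32
F3 | step 6 | racemic methyl 4-ethoxy-3-hydroxy-8a-methyl-3-(propan-2-yl)-1,2,3,5,8,8a-hexahydroazulene-6-carboxylate (configuration not defined) | CC(C)C2(O)CCC3(C)CC=C(C(=O)OC)CC(OCC)=C32
F4 | step 6 | racemic methyl 8a-methyl-4-oxo-3-(propan-2-yl)-1,2,4,5,8,8a-hexahydroazulene-6-carboxylate | CC(C)C2=C3C(=O)CC(C(=O)OC)=CCC3(C)CC2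
F5 | step 6 | racemic methyl (4R*,8aR*)-4-hydroxy-8a-methyl-3-(propan-2-yl)-1,2,4,5,8,8a-hexahydroazulene-6-carboxylate (both enantiomers written) | CC(C)C2=C3[C@H](O)CC(C(=O)OC)=CC[C@@]3(C)CC2.CC(C)C2=C3[C@@H](O)CC(C(=O)OC)=CC[C@]3(C)CC2
F6 | step 6 | methyl (4R,8aR)-4-acetoxy-8a-methyl-3-(propan-2-yl)-1,2,4,5,8,8a-hexahydroazulene-6-carboxylate | CC(C)C2=C3[C@H](OC(C)=O)CC(C(=O)OC)=CC[C@@]3(C)CC2
F7 | step 17 | 4-(benzyloxy)-3-methoxybenzoic anhydride | COc1cc(ccc1OCc1ccccc1)C(=O)OC(=O)c1ccc(OCc2ccccc2)c(OC)c1
F8 | step 7 | (8aR)-4-ethoxy-8a-methyl-3-oxo-1,2,3,5,8,8a-hexahydroazulene-6-carboxylic acid | O=C2CC[C@]3(C)CC=C(C(=O)O)CC(OCC)=C32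
F9 | step 7 | (8aR)-4-ethoxy-3-hydroxy-8a-methyl-3-(propan-2-yl)-1,2,3,5,8,8a-hexahydroazulene-6-carboxylic acid (C3 configuration not defined) | CC(C)C2(O)CC[C@]3(C)CC=C(C(=O)O)CC(OCC)=C32
F10 | step 7 | (8aR)-8a-methyl-4-oxo-3-(propan-2-yl)-1,2,4,5,8,8a-hexahydroazulene-6-carboxylic acid | CC(C)C2=C3C(=O)CC(C(=O)O)=CC[C@@]3(C)CC2
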